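**Retrosynthetic overview**

1. Numbering: ring A = C1 (chain carbon)–C2–C3–C4–C5–C6, ring B = C4–C5–C7–C12, ring C = C7–C8–C11–C12, ring D = C8–C9–C10–C11. The strategy rests on ring B. Apart from the fusion bonds C4–C5 and C7–C12 it consists only of C4–C12 and C5–C7, and these two bonds alone tie a plain cyclohexane (ring A) to a mirror-symmetric bicyclo[2.2.0]hexane (rings C and D).
2. Retro-[2+2] across C4–C12 and C5–C7 leads to cyclohex-2-enone (carbonyl = C6, β-carbon = C4) and cis-bicyclo[2.2.0]hex-2-ene. In the forward sense a chiral oxazaborolidine–AlBr3 Lewis acid on the enone fixes the absolute configuration.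
3. The C6 carbonyl then serves C1. Aldol condensation with the C8 aldehyde of the protected glycerol ether forms the C1–chain bond. Reductive transposition of the enone tosylhydrazone deletes the oxygen and leaves a C1=C6 alkene of fixed position, so a 1-alkyl ketone never has to be enolised toward C1 rather than C5. Hydrogenation on the face away from ring B sets C1 whatever mixtures came before.
4. The bicyclic alkene comes from cis-cyclobutane-1,2-dicarboxylic anhydride through the thiolane, its α-chloro sulfone and a Ramberg–Bäcklund contraction. The aldehyde comes from 2,2-dimethyl-1,3-dioxan-5-ol and 1,8-dibromooctane.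
5. Ring order: D (bought), C (step 5), A (bought), B (step 6, last).

Key step: step 6

Assumption: the sense of induction is taken from the accepted binding model of these catalysts (carbonyl oxygen on boron, enone α-C–H in contact with the ring oxygen, one aryl group lying over the C=C bond). By this model the (S)-prolinol series leaves the Si face of the enone β-carbon open, and the drawn enantiomer needs bonding at the Re face, so the (R)-prolinol catalyst is used.

**Step 1**
Reactants: 1 cis-cyclobutane-1,2-dicarboxylic anhydride
Product: 2 cis-1,2-bis(hydroxymethyl)cyclobutane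
Conditions: LiAlH4, THF, 0 °C to reflux; H2O, aq NaOH work-up
Reagents that add atoms: none
Why: Hydride reduction of a cyclic anhydride to the 1,4-diol leaves the two ring carbons untouched, so the cis (meso) arrangement that later becomes the C8–C11 fusion of ring D is carried over.

**Step 2**
Reactants: 2 cis-1,2-bis(hydroxymethyl)cyclobutane
Product: 3 cis-cyclobutane-1,2-diyldimethanediyl bis(methanesulfonate)
Conditions: MsCl, Et3N, CH2Cl2, 0 °C
Reagents that add atoms: methanesulfonyl chloride CS(=O)(=O)Cl
Why: Sulfonate ester formation on two unhindered primary alcohols turns both oxygens into leaving groups without affecting the ring stereocentres.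

**Step 3**
Reactants: 3 bis(methanesulfonate)
Product: 4 cis-3-thiabicyclo[3.2.0]heptane
Conditions: Na2S·9H2O, EtOH–H2O, reflux
Reagents that add atoms: sodium sulfide [Na+].[Na+].[S-2]
Why: Double SN2 displacement by sulfide, the second one a 5-exo-tet ring closure, is the standard thiolane synthesis and is favoured here by the cis arrangement of the two side arms.

**Step 4**
Reactants: 4 cis-3-thiabicyclo[3.2.0]heptane
Product: 6 cis-fused 2-chloro-3-thiabicyclo[3.2.0]heptane 3,3-dioxide (racemic; epimers at C–Cl), via α-chloro sulfide 5 (not isolated)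
Conditions: NCS, CH2Cl2, 0 °C to rt; then mCPBA (2.2 equiv), 0 °C to rt
Reagents that add atoms: N-chlorosuccinimide O=C1CCC(=O)N1Cl; 3-chloroperbenzoic acid OOC(=O)c1cccc(Cl)c1
Why: The ring contraction of step 5 needs a leaving group on one α-carbon, so the sulfide is α-chlorinated with NCS (chlorosulfonium salt, then Pummerer-type shift) and oxidised in the same flask with peracid to the sulfone; the two α-CH2 groups are equivalent and the C–Cl configuration is lost again in step 5.

**Step 5**
Reactants: 6 α-chloro sulfone
Product: 8 cis-bicyclo[2.2.0]hex-2-ene, via episulfone 7 (not isolated)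
Conditions: KOtBu, DMSO, 20 °C; vacuum transfer into CH2Cl2, H2O washes, 4 Å MS; stored cold as a titrated CH2Cl2 solution
Reagents that add atoms: none
Why: Ramberg–Bäcklund reaction: deprotonation at the unchlorinated α-carbon, 1,3-displacement of chloride to the episulfone and cheletropic loss of SO2 form the C7=C12 double bond and contract the five-membered ring to ring C, the cis fusion being the only one a bicyclo[2.2.0] frame allows; the work-up removes every Lewis base that would poison step 6.

**Step 6**
Reactants: 8 cis-bicyclo[2.2.0]hex-2-ene (excess, unreacted part recovered by vacuum transfer); 9 cyclohex-2-enone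
Product: 11 cis-anti-cis-anti-cis tetracyclo[6.4.0.0^2,7.0^3,6]dodecan-9-one (C6 ketone; local descriptors 4S,5S,7S,8R,11S,12S), via trans-fused C5 epimer 10 (not isolated)
Conditions: AlBr3 adduct of (3aR)-3,3-diphenyl-1-(2,4,6-trifluorophenyl)tetrahydro-1H,3H-pyrrolo[1,2-c][1,3,2]oxazaborole (50 mol%, made beforehand from (R)-α,α-diphenylprolinol, 2,4,6-trifluorophenylboronic acid and slightly less than one equivalent of AlBr3), CH2Cl2, −75 °C, hν (366 nm); Et3N quench at −75 °C; then basic Al2O3, CH2Cl2, rt
Reagents that add atoms: none
Why: Binding of the carbonyl oxygen of 9 to boron moves its strong π→π* band into the 366 nm region, so the complex takes nearly all the light and the weak n→π* tail of free 9 (the racemic background) is kept small by the high catalyst loading; this is the known chiral Lewis acid catalysed enantioselective intermolecular enone–alkene [2+2] photocycloaddition. After intersystem crossing the triplet bonds from its β-carbon C4 to C12 of 8, and after spin inversion the 1,4-biradical joins C5 to C7, so four-membered ring B is closed stepwise by radical recombination (formal [2+2]), and head-to-head versus head-to-tail isomers cannot occur because a mirror plane relates the two alkene carbons of 8. C4 is set by the catalyst, whose aryl group covers one face of the bound enone and leaves the Re face of C4 open. C12 and C7 are set by 8 itself: ring D blocks its endo face, so both new bonds are exo (rings B and D anti across ring C), and the choice between its two enantiotopic alkene carbons, which decides whether rings A and C end up anti or syn across ring B, is made by steric repulsion in favour of anti. C5 is set under thermodynamic control, since closure may give strained trans-fused 10 beside 11, and enolisation on basic Al2O3 inverts only C5, so both end as cis-fused 11. The step therefore needs enone face selectivity (catalyst), exo and anti selectivity (shape of 8) and survival of the strained alkene next to an aluminium Lewis acid (−75 °C, no free AlBr3, cold quench).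

**Step 7**
Reactants: 12 2,2-dimethyl-1,3-dioxan-5-ol; 13 1,8-dibromooctane
Product: 15 5-(8-bromooctyloxy)-2,2-dimethyl-1,3-dioxane, via sodium alkoxide 14 (not isolated)
Conditions: NaH, DMF, 0 °C; then 13 (4 equiv), 0 °C to rt
Reagents that add atoms: sodium hydride [Na+].[H-] (sodium held in 14 only)
Why: Williamson ether synthesis of a secondary alkoxide with a primary bromide, in which the excess of the dibromide suppresses the second substitution.

**Step 8**
Reactants: 15 bromide
Product: 16 8-[(2,2-dimethyl-1,3-dioxan-5-yl)oxy]octanal
Conditions: Me3NO (anhydrous, 4 equiv), DMSO, rt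
Reagents that add atoms: trimethylamine N-oxide C[N+](C)(C)[O-]
Why: Kornblum-type oxidation in its amine N-oxide form: SN2 attack of the N-oxide oxygen on the primary bromide and base-induced loss of trimethylamine give the aldehyde at room temperature under conditions that are harmless to the acetonide.

**Step 9**
Reactants: 11 C6 ketone; 16 aldehyde
Product: 18 aldol adduct (11 bearing at C1 a 1-hydroxy-8-[(2,2-dimethyl-1,3-dioxan-5-yl)oxy]octyl group; mixture at C1 and at the carbinol carbon), via lithium enolate 17 (not isolated)
Conditions: LiN(i-Pr)2, THF, −78 °C; then 16, −78 °C; aq NH4Cl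
Reagents that add atoms: lithium diisopropylamide CC(C)[N-]C(C)C.[Li+] (lithium held in 17 only)
Why: Directed aldol addition: the hindered amide base takes a proton from the C1 methylene and not from the C5 methine, whose enolate would put an sp2 carbon into strained ring B, and the two new centres (C1 and the carbinol carbon) need no control because both become sp2 in step 10.

**Step 10**
Reactants: 18 aldol adduct
Product: 20 (E)-exocyclic enone (C6 ketone with C1=CH–(CH2)7–O–dioxanyl), via mesylate 19 (not isolated)
Conditions: MsCl, Et3N, CH2Cl2, 0 °C; then DBU, rt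
Reagents that add atoms: methanesulfonyl chloride CS(=O)(=O)Cl (held in 19 only)
Why: Mesylation followed by E1cB elimination through the C1 enolate gives the conjugated exocyclic enone, the E isomer being favoured because it keeps the chain away from the carbonyl oxygen, while C5 stays cis-fused since that is its stable configuration.

**Step 11**
Reactants: 20 enone
Product: 21 C6 tosylhydrazone of 20
Conditions: TsNHNH2, PPTS (cat.), THF, 4 Å MS, 45 °C
Reagents that add atoms: 4-methylbenzenesulfonohydrazide Cc1ccc(cc1)S(=O)(=O)NN
Why: Acid-catalysed condensation of a ketone with a sulfonyl hydrazide; the aprotic medium with sieves takes up the water formed and so protects the acetonide, and the C=N geometry is of no consequence.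

**Step 12**
Reactants: 21 tosylhydrazone
Product: 24 C1=C6 alkene (ring A cyclohexene carrying the saturated C8 chain on C1; acetonide intact), via N-boryl hydrazide 22 (not isolated), via allylic diazene 23 (not isolated)
Conditions: catecholborane, CHCl3, −40 to 0 °C; then NaOAc·3H2O, 0 °C to reflux
Reagents that add atoms: catecholborane B1Oc2ccccc2O1 (boron held in 22 only)
Why: Reductive 1,3-transposition of an enone tosylhydrazone (hydride addition to C=N, loss of sulfinate, retro-ene loss of N2 from the allylic diazene): hydrogen ends up on C6 and on the former exocyclic carbon, so the double bond can only arrive at C1=C6, and any enone that had slipped to the endocyclic C1=C2 position would give the same alkene.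

**Step 13**
Reactants: 24 alkene
Product: 25 saturated acetonide (chain on C1 cis to ring B)
Conditions: H2 (1 atm), PtO2, EtOAc, rt
Reagents that add atoms: none
Why: Heterogeneous syn hydrogenation of a trisubstituted cyclohexene: the ladder attached through C5–C7 and C4–C12 covers the upper face of ring A, so the alkene should bind to platinum with the face that carries H4 and H5 and the new C1–H bond forms there, which places the chain cis to ring B (1S) as in the target.

**Step 14**
Reactants: 25 saturated acetonide
Product: 26 target CNP0193334.1 (local descriptors 1S,4R,5S,7R,8R,11S,12S)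
Conditions: 1 M aq HCl, THF, rt
Reagents that add atoms: none
Why: Acid hydrolysis of the isopropylidene acetal frees the 1,3-diol, and the saturated ladder and the ether linkage are inert to dilute acid.

**Compound list**

1 | cis-cyclobutane-1,2-dicarboxylic anhydride | O=C1OC(=O)[C@H]2CC[C@@H]12 | starting material
2 | cis-1,2-bis(hydroxymethyl)cyclobutane | OC[C@H]1CC[C@H]1CO | intermediate
3 | cis-cyclobutane-1,2-diyldimethanediyl bis(methanesulfonate) | CS(=O)(=O)OC[C@H]1CC[C@H]1COS(C)(=O)=O | intermediate
4 | cis-3-thiabicyclo[3.2.0]heptane | C1SC[C@H]2CC[C@@H]12 | intermediate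
5 | cis-fused 2-chloro-3-thiabicyclo[3.2.0]heptane (racemic, C–Cl undefined, not isolated) | ClC1SC[C@H]2CC[C@@H]12 | intermediate
6 | cis-fused 2-chloro-3-thiabicyclo[3.2.0]heptane 3,3-dioxide (racemic, C–Cl undefined) | ClC1S(=O)(=O)C[C@H]2CC[C@@H]12 | intermediate
7 | episulfone: thiirane 1,1-dioxide fused anti on C2–C3 of bicyclo[2.2.0]hexane (not isolated) | O=S1(=O)[C@H]2[C@@H]1[C@@H]1CC[C@@H]12 | intermediate
8 | cis-bicyclo[2.2.0]hex-2-ene | C1=C[C@H]2CC[C@@H]12 | intermediate
9 | cyclohex-2-enone | O=C1C=CCCC1 | starting material
10 | trans-fused (A/B) C5 epimer of 11 (not isolated) | C1CC[C@@H]2[C@@H](C1=O)[C@H]1[C@@H]3CC[C@@H]3[C@@H]21 | intermediate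
11 | cis-anti-cis-anti-cis tetracyclic C6 ketone | C1CC[C@@H]2[C@H](C1=O)[C@H]1[C@@H]3CC[C@@H]3[C@@H]21 | intermediate
12 | 2,2-dimethyl-1,3-dioxan-5-ol | OC1COC(C)(C)OC1 | starting material
13 | 1,8-dibromooctane | BrCCCCCCCCBr | starting material
14 | sodium 2,2-dimethyl-1,3-dioxan-5-olate (not isolated) | [Na+].[O-]C1COC(C)(C)OC1 | intermediate
15 | 5-(8-bromooctyloxy)-2,2-dimethyl-1,3-dioxane | BrCCCCCCCCOC1COC(C)(C)OC1 | intermediate
16 | 8-[(2,2-dimethyl-1,3-dioxan-5-yl)oxy]octanal | O=CCCCCCCCOC1COC(C)(C)OC1 | intermediate
17 | C1=C6 lithium enolate of 11 (not isolated) | C1C[C@@H]2[C@H](C(O[Li])=C1)[C@H]1[C@@H]3CC[C@@H]3[C@@H]21 | intermediate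
18 | aldol adduct (C1 and carbinol carbon undefined) | C1C[C@@H]2[C@H](C(=O)C1C(O)CCCCCCCOC1COC(C)(C)OC1)[C@H]1[C@@H]3CC[C@@H]3[C@@H]21 | intermediate
19 | mesylate of 18 (not isolated) | C1C[C@@H]2[C@H](C(=O)C1C(OS(C)(=O)=O)CCCCCCCOC1COC(C)(C)OC1)[C@H]1[C@@H]3CC[C@@H]3[C@@H]21 | intermediate
20 | (E)-exocyclic enone | C1C[C@@H]2[C@H](C(=O)/C1=C/CCCCCCCOC1COC(C)(C)OC1)[C@H]1[C@@H]3CC[C@@H]3[C@@H]21 | intermediate
21 | tosylhydrazone of 20 (C=N geometry undefined) | C1C[C@@H]2[C@H](C(=NNS(=O)(=O)c3ccc(C)cc3)/C1=C/CCCCCCCOC1COC(C)(C)OC1)[C@H]1[C@@H]3CC[C@@H]3[C@@H]21 | intermediate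
22 | N-(1,3,2-benzodioxaborol-2-yl) tosylhydrazide, hydride delivered to C6 from the open face (not isolated) | C1C[C@@H]2[C@H]([C@@H](N(NS(=O)(=O)c3ccc(C)cc3)B3Oc4ccccc4O3)/C1=C/CCCCCCCOC1COC(C)(C)OC1)[C@H]1[C@@H]3CC[C@@H]3[C@@H]21 | intermediate
23 | allylic diazene at C6 (not isolated) | C1C[C@@H]2[C@H]([C@@H](N=N)/C1=C/CCCCCCCOC1COC(C)(C)OC1)[C@H]1[C@@H]3CC[C@@H]3[C@@H]21 | intermediate
24 | C1=C6 alkene with the C8 chain on C1 | C1C[C@@H]2[C@H](C=C1CCCCCCCCOC1COC(C)(C)OC1)[C@H]1[C@@H]3CC[C@@H]3[C@@H]21 | intermediate
25 | saturated acetonide, chain cis to ring B | CC1(C)OCC(CO1)OCCCCCCCC[C@H]1CC[C@@H]2[C@H](C1)[C@H]1[C@@H]3CC[C@@H]3[C@@H]21 | intermediate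
26 | CNP0193334.1, 2-O-alkyl glycerol of the ladderane octanol | OCC(CO)OCCCCCCCC[C@H]1CC[C@@H]2[C@H](C1)[C@H]1[C@@H]3CC[C@@H]3[C@@H]21 | target

**Step count**

Total step count: 14.
Longest linear sequence: 12 (steps 1–6, then 9–14).

**Steps most likely to fail**

**Step 6.** What may go wrong: cationic opening or oligomerisation of the strained alkene by the aluminium Lewis acid, competing racemic reaction of unbound enone, or incomplete shielding of one enone face.

Fallback: give up asymmetric catalysis and resolve. It sets out from 8 and 9 and comes back at 11.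
- Direct irradiation at about 350 nm in CH2Cl2 at −40 °C without any Lewis acid, followed by basic Al2O3, should give 11 together with the mirror-image ketone F1.
- Li(s-Bu)3BH reduces the pair from the open face to the C6 alcohol F2 and the mirror-image alcohol F3.
- Esterification with (S)-O-methylmandelic acid (DCC, DMAP) gives the mandelate of the wanted series F4 and the mandelate of the mirror-image series F5. These are diastereomers and are separated by chromatography or crystallisation.
- LiOH cleaves F4 back to F2, and Dess–Martin periodinane returns enantiopure 11.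

**Step 13.** What may go wrong: poor facial selectivity, or migration of the double bond on the metal surface before hydrogen is delivered.

Fallback: replace surface hydrogenation by hydroboration. This adds hydrogen to C1 and boron to C6 in one concerted syn event on the open face, and it leaves a polar handle that allows a minor diastereomer to be removed. It sets out from 24 and comes back at 25.
- BH3·SMe2 followed by H2O2/NaOH gives the trans-1-alkyl C6 alcohol F6.
- Dess–Martin periodinane gives the 1-alkyl C6 ketone F7.
- TsNHNH2 gives the saturated tosylhydrazone F8.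
- Catecholborane followed by NaOAc·3H2O reduces C6 to CH2 under near-neutral conditions and gives 25.

**Step 11.** What may go wrong: slow condensation at the hindered C6 carbonyl, or conjugate addition of the hydrazide with ring closure to a pyrazoline.

Fallback: remove the oxygen as a triflate instead of as a hydrazone. It sets out from 20 and comes back at 24.
- 1,4-Hydrosilylation (Et3SiH, RhCl(PPh3)3, benzene, 50 °C) delivers hydride to the exocyclic carbon. It gives the C1=C6 triethylsilyl enol ether F9 as a single regioisomer.
- CsF and PhNTf2 in DME convert F9 into the C1=C6 enol triflate F10.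
- Pd(OAc)2, PPh3, HCO2H and Et3N in DMF at 60 °C reduce the C–O bond and give 24.

**Further compounds**

F1 | step 6 | mirror image of ketone 11 | C1CC[C@H]2[C@@H](C1=O)[C@@H]1[C@H]3CC[C@H]3[C@H]21
F2 | step 6 | C6 alcohol of the series of 11 (OH cis to ring B) | C1CC[C@@H]2[C@H]([C@H]1O)[C@H]1[C@@H]3CC[C@@H]3[C@@H]21
F3 | step 6 | mirror image of alcohol F2 | C1CC[C@H]2[C@@H]([C@@H]1O)[C@@H]1[C@H]3CC[C@H]3[C@H]21
F4 | step 6 | (S)-O-methylmandelate of F2 | C1CC[C@@H]2[C@H]([C@H]1OC(=O)[C@@H](OC)c1ccccc1)[C@H]1[C@@H]3CC[C@@H]3[C@@H]21
F5 | step 6 | (S)-O-methylmandelate of F3 | C1CC[C@H]2[C@@H]([C@@H]1OC(=O)[C@@H](OC)c1ccccc1)[C@@H]1[C@H]3CC[C@H]3[C@H]21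
F6 | step 13 | trans-1-alkyl C6 alcohol (H1 and OH on the open face) | C1C[C@@H]2[C@H]([C@H](O)[C@H]1CCCCCCCCOC1COC(C)(C)OC1)[C@H]1[C@@H]3CC[C@@H]3[C@@H]21
F7 | step 13 | 1-alkyl C6 ketone, chain cis to ring B | C1C[C@@H]2[C@H](C(=O)[C@H]1CCCCCCCCOC1COC(C)(C)OC1)[C@H]1[C@@H]3CC[C@@H]3[C@@H]21
F8 | step 13 | tosylhydrazone of F7 | C1C[C@@H]2[C@H](C(=NNS(=O)(=O)c3ccc(C)cc3)[C@H]1CCCCCCCCOC1COC(C)(C)OC1)[C@H]1[C@@H]3CC[C@@H]3[C@@H]21
F9 | step 11 | C1=C6 triethylsilyl enol ether | C1C[C@@H]2[C@H](C(O[Si](CC)(CC)CC)=C1CCCCCCCCOC1COC(C)(C)OC1)[C@H]1[C@@H]3CC[C@@H]3[C@@H]21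
F10 | step 11 | C1=C6 enol triflate | C1C[C@@H]2[C@H](C(OS(=O)(=O)C(F)(F)F)=C1CCCCCCCCOC1COC(C)(C)OC1)[C@H]1[C@@H]3CC[C@@H]3[C@@H]21
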